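The data stem from a simulated flask with made-up constants; scatter was added.

Treat the loss of D around its peak as a steady drain, not as a share of D. Here is what you have and what you asked.

| setting | theta | delta | flask |
|---|---|---|---|
| E | 0.10 M | 0.15 M | 0.20 M |
| remark | run made earlier | run made earlier |  |
| time |  |  | 6.0 d |

| run | time / d | D / % | E / % |
|---|---|---|---|
| theta | 0.125 | 22.7 | 49.3 |
| theta | 0.250 | 37.6 | 24.1 |
| theta | 0.417 | 44.4 | 9.2 |
| theta | 0.625 | 40.3 | 3.3 |
| theta | 1.25 | 13.9 | 0.1 |
| theta | 2.00 | 5.0 | 0.9 |
| theta | 4.00 | 0.6 | 0.1 |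
| delta | 0.125 | 26.8 | 48.4 |
| delta | 0.250 | 46.2 | 23.7 |
| delta | 0.417 | 56.7 | 9.1 |
| delta | 0.625 | 56.8 | 2.4 |
| delta | 1.25 | 37.1 | 0 |
| delta | 2.00 | 11.4 | 0.1 |
| delta | 4.00 | 0.8 | 0.4 |

(each reading ± 0.5 percentage points)

- a reading or a percentage of D counts all its forms, free or not

* time, not beyond 6.0 d, at which the flask holds most D
* the amount of D, in percent of the E charged, at that time

In the delta run, between 0.625 d and 1.25 d, D and E together fall at 0.0530 M/d. Call this the drain: the amount per day leaving D and E together after the early loss, a zero-order loss. The theta run gives 0.0474 M/d over that stretch, with less D standing.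

The delta reading at 0.250 d gives E a first-order constant of 5.76 /d. I reckon that D stops rising when the feed from E, this constant times the E standing, falls to the drain. In your flask that gives 0.534 d, with 4.61% of the E left.

At 0.417 d, the amount that is neither D nor E stands at 0.0464 M in theta and 0.0513 M in delta. I carry that rise per unit of charge on to your charge and add the drain up to the peak, which gives 0.0624 M missing. So I commit to 0.534 d and 64.2%.

The forecast you sent says 0.55 d and 65%, a little above mine, on the ground that “D removal is saturated, near zero-order”.

The flask gives 0.553 d and 64.8%, so the forecast held.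

    X → J (k = 0.390 /h)
    X ⇌ D (K = 2.90, k = 6.40 /h)
    X ⇌ Z (K = 2.40, k = 2.60 /h)
    E → X (k = 0.240 /h)
    G ⇌ D, rate k5*(cs5 - [D]) while solid is left; crystals form when [D] > cs5 (solubility = 18.0 mM, k = 8.40 /h)

Now take the neighbour flask charged with 0.12 M of E. The same drain puts its peak at 0.446 d, with 7.68% of its E left. The same rise per unit of charge, counted from theta, gives 0.0499 M missing there, so the reckoning gives 50.7%. That neighbour flask reached 50.7% of D.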